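Remark on the chemistry: ring A locants C1–C6 of the target are kept for every intermediate. (−)-Quinic acid is the source of ring A, and its own numbering (q) maps as C1q = C3, C2q = C4, C3q = C5, C4q = C6, C5q = C1, C6q = C2. Compounds 22 and 23 have the configuration of 28 at C1, C3, C5, C6 and C7, so the key-step structures need no stereochemical correction, only the change of spectator groups explained below.

## Structural features

The target is a bicyclo[3.3.1]nonan-9-one: ring A (C1–C6) and ring B (C3, C4, C5, C7, C8, C9) share the bridgeheads C3 and C5 and the one-carbon ketone bridge C4. Ring A carries the (E)-dodec-2-enamide on C1, a methylene at C2, a tertiary hydroxyl on the bridgehead C3 and a secondary hydroxyl on C6; ring B carries a methoxy group on C7 and a cis-epoxide across C8–C9. On ring A, N1, O3 and O6 lie on one face (the O-face) and the ring B carbons C7 and C9 on the other (the C-face), so C7 and C9 are 1,3-diaxial. On ring B the methoxy group and the epoxide oxygen are both exo, that is syn to the C4 bridge. Seven stereocentres are packed together: the cis amino alcohol C1/C6, the array C6/C5/C7 around one bridgehead, C7/C8/C9 on ring B and the quaternary carbinol C3. Fragile elements are the epoxide, the beta-hydroxy ketone C6–OH/C4=O (retro-aldol under base), the tertiary alpha-ketol C3–OH/C4=O and the conjugated amide. The real difficulty is to build the 1,3-diaxial junction of ring B on a fully substituted ring A while keeping O4 (a ketone at the end) distinguishable from O6 (a free hydroxyl at the end). The key step uses the C7–C8 bond of ring B: C7 is an oxygen-bearing carbon next to C8 of the latent C8=C9 alkene, the pattern of an aldehyde on C5 and a (Z)-alkenyl metal on C3, and the hydroxyl created at C7 then steers the epoxide.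

## Logic of the disconnections

28 to 25. No skeletal bond is cut. The O6–H bond is traced to an O6–Si bond (27), the C4 carbonyl to a C4–OH (26), and the C3/C4 diol to the isopropylidene acetal of 25. In 26 the only secondary hydroxyl is at C4, because C3–OH is tertiary and O6 is silylated, so the oxidation needs no selectivity. The more obvious pattern (a carbamate on N and one acetal spanning O4 and O6) would instead need a late oxazolidinone to tell O4 from O6, and its final hydrolytic opening in the acylated form is regiochemically uncertain. The demand is that acetal removal spares the epoxide and the silyl ether and that the oxidant does not cleave the 1,2-diol.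

25 to 23. The O7–CH3 bond and the two epoxide C–O bonds (C8–O, C9–O) are cut. This removes the stereocentres C8 and C9 and leaves an allylic alcohol whose hydroxyl can deliver a peracid to the exo face of ring B. The demands are cis-directed epoxidation and O-methylation without touching the amide N–H.

23 to 22 (key). The C7–C8 bond is cut, opening ring B to a ring A aldehyde (C7 on C5) and a (Z)-alkenyl iodide (C9=C8–I on C3). This removes one ring, one skeletal bond and the C7 stereocentre. C4 stays an ether oxygen, so 22 is not a beta-keto aldehyde. The price of the O3/O4 acetal is that ring A has no conformational lock and must flip into the chair with C7 and C9 axial before closure.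

22 to 16. The C8–I bond and the cis C–H bonds of the alkene are traced to a terminal alkyne (21, 19, 18), and the aldehyde carbon C7 to a vinyl group by cutting its C=C bond (18, 16). Both reacting partners of the key step thus become inert vinyl and ethynyl substituents. The forward steps must cleave the vinyl group in the presence of the alkyne and the conjugated amide, and reduce the iodoalkyne to the (Z)-iodoalkene without touching the side chain.

16 to 14. The C3–C9 bond is cut (acetylide plus C3 ketone); the acetal of 16 comes from the diol unit of 15. This removes the quaternary stereocentre. The forward addition must come from the C-face.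

14 to 12. The C4–O bond (enol ether oxidation, 13) and the C5–C7 bond (conjugate addition to the enone 12) are cut. Two stereocentres fall away and a simple cis-4-oxy-5-amido-cyclohexenone remains. Both additions must occur trans to their neighbours: C7 anti to O6, then O4 anti to C7.

12 to 8. The C4=C5 alkene is traced to a beta-elimination of the C5 oxygen (11, 10), and the C3 carbonyl to the carboxyl-bearing carbinol of 8, whose carboxyl carbon is excised (9). This connects the enone to a quinate skeleton that already holds O6 and N1 in the right configuration. The base must expel the acetal oxygen and not the amide.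

8 to 3. The amide C–N bond (7 plus 6) and the C1–N bond are cut; the latter is a C1–O bond of 3 with inverted configuration (5, 4). Acylating at this point puts the finished side chain on nitrogen once and for all, which saves a carbamate exchange later. The demands are a clean SN2 displacement at a secondary ring carbon and a side chain that survives fifteen further steps.

3 to 1. Only protecting-group bonds are cut (ester, acetal, lactone 2). 1 supplies C6 with its oxygen and the C1 oxygen with the configuration needed for inversion.

## Other disconnections considered

Alternative 1: The cut is the C1–N bond. In the forward sense the O6 carbamate A1 of a nitrogen-free bicycle is treated with Rh2(OAc)4, PhI(OAc)2 and MgO, and the rhodium nitrene inserts into the cis C1–H bond to give the cis-fused oxazolidinone A2.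
- In favour: nitrogen enters last and with retention, so the cis N1/O6 relation follows from the mechanism, and no beta-amino ketone has to be carried.
- Against: the step builds no ring and no C–C bond, so the whole bicycle with six stereocentres must be made anyway. The C1–H bond is an unactivated secondary C–H deactivated by the neighbouring C6–O, and it competes with the tertiary C5–H, which is also cis and vicinal to O6. A2 still needs N-acylation and an endocyclic carbamate cleavage whose regiochemistry is not secure.
- Comparison: on stereocontrol at C1 it equals the chosen plan (retentive insertion against SN2 inversion). It is better in keeping nitrogen out of seventeen steps. It is worse in that a site-selective C–H functionalisation sits at the very end, and in adding two steps after the insertion. It could be combined with the same ring B closure, so it is a complement more than a rival.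

Alternative 2: The cut is the C3–C4 bond. A cis-cyclooctenone A3 carrying the C4 aldehyde on C5 is treated with a triazolium-derived carbene and i-Pr2NEt; the acyl anion equivalent adds across the ring to the C3 ketone and gives the bridged acyloin A4.
- In favour: one step forms both rings, the quaternary carbinol C3 and the C4 ketone in its final oxidation state, so no C4 protection or O4/O6 differentiation is needed. The C3 configuration is fixed by the bridge geometry, and the competing 1,4-addition to the enone would close a four-membered ring and should not interfere.
- Against: A3 is an eight-membered ring with four stereocentres (C1, C5, C6, C7) and is much harder to reach than a chiral-pool cyclohexane. Its aldehyde is alpha-branched and flanked by two beta-oxygens, so it may epimerise or eliminate under the amine base. The acceptor is a conjugated, less electrophilic ketone, and the benzoin step is reversible.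
- Comparison: it is better on ring and bond count per step and on redox economy. It is equal in that C7 must be right in both plans, set before closure there and during closure here. It is worse on precursor access and base sensitivity, and the medium-ring synthesis would probably make the total step count longer.

Alternative 3: The cuts are the C4–C5 and O–C6 bonds. The C3-bound aldoxime of cyclooctadiene A5 is oxidised with NaOCl to a nitrile oxide that adds across the ring to the (Z)-C5=C6 alkene, giving the isoxazoline-bridged bicycle A6.
- In favour: two bonds, three rings and the stereocentres C5 and C6 form in one suprafacial step, which puts the C4 bridge and O6 cis by mechanism. N–O cleavage (for example with Mo(CO)6) would then give the C4 ketone and the C6 hydroxyl directly. On the O4/O6 problem this is better than the chosen plan.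
- Against: A5 needs a quaternary C3 with the aldoxime, nitrogen on C1 and the C7 ether already in place on a medium ring. Which alkene face reacts relative to C1 and C7 depends on ring conformation and not on the mechanism. Hypochlorite may chlorinate the carbamate N–H, and the later epoxidation faces a methyl ether, not a hydroxyl, so it must rely on sterics alone.
- Comparison: it equals the chosen plan in resting on a robust reaction class. It is better on bonds and stereocentres per step and on the beta-hydroxy ketone. It is worse on precursor access and on control of C7 and of the epoxide face, and the step count would likely be no lower.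

Key step: step 15

## Route

Step 1
Reactants: 1 (−)-quinic acid
Product: 2 quinic acid 1,5-lactone 3,4-O-isopropylidene acetal
Conditions: Me2C(OMe)2, TsOH·H2O (cat.), acetone, reflux
Reagents that add atoms: 2,2-dimethoxypropane, COC(C)(C)OC
Why: Acid-catalysed lactonisation joins the carboxyl group to the cis-1,3 hydroxyl (C5q) while transketalisation caps the cis-3,4-diol; no stereocentre changes and O5q is set apart from O3q/O4q.

Step 2
Reactants: 2 quinic acid 1,5-lactone 3,4-O-isopropylidene acetal
Product: 3 methyl 3,4-O-isopropylidenequinate
Conditions: NaOMe (0.2 equiv), MeOH, 0 °C to rt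
Reagents that add atoms: methanol, CO
Why: Methoxide transesterification opens the strained bridged lactone and frees the secondary C5q hydroxyl (C1 of ring A, on the C-face); the tertiary hydroxyl stays inert.

Step 3
Reactants: 3 methyl 3,4-O-isopropylidenequinate
Product: 5 methyl 5-azido-5-deoxy-3,4-O-isopropylidene-5-epi-quinate, via 5-O-triflate 4 (not isolated)
Conditions: Tf2O, pyridine, CH2Cl2, −20 °C; then NaN3, DMF, rt
Reagents that add atoms: sodium azide, [Na+].[N-]=[N+]=[N-]
Why: Only the secondary hydroxyl is sulfonylated, and SN2 displacement by azide inverts C1 so that nitrogen ends on the O-face, cis to the acetal oxygen that becomes O6. No anti hydrogen is available toward C6, which limits E2 to the C2 side.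

Step 4
Reactants: 5 methyl 5-azido-5-deoxy-3,4-O-isopropylidene-5-epi-quinate; 6 (E)-dodec-2-enoic acid
Product: 8 methyl 5-deoxy-5-[(E)-dodec-2-enamido]-3,4-O-isopropylidene-5-epi-quinate, via amine 7 (not isolated)
Conditions: PMe3, THF/H2O, rt, concentrate; then 6, EDC·HCl, HOBt (cat.), i-Pr2NEt, CH2Cl2, 0 °C to rt
Reagents that add atoms: none
Why: Staudinger reduction followed by carbodiimide amide coupling. The amine is trans-1,3 to the ester, so it cannot lactamise, and it is the only group acylated. Excess phosphine is stripped before the unsaturated acid is added.

Step 5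
Reactants: 8 methyl 5-deoxy-5-[(E)-dodec-2-enamido]-3,4-O-isopropylidene-5-epi-quinate
Product: 10 all-cis 5-[(E)-dodec-2-enamido]-3,4-(isopropylidenedioxy)cyclohexan-1-one (ring A: C3 ketone; O5/O6 acetal; N on C1), via diol 9 (not isolated)
Conditions: NaBH4, EtOH, 0 °C to rt; then NaIO4, THF/H2O (pH 7), 0 °C
Reagents that add atoms: none
Why: Borohydride reduces the activated alpha-hydroxy ester to a 1,2-diol, and periodate glycol cleavage excises the former carboxyl carbon to leave the C3 ketone; the conjugated amide is untouched by both reagents.

Step 6
Reactants: 10 all-cis 5-[(E)-dodec-2-enamido]-3,4-(isopropylidenedioxy)cyclohexan-1-one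
Product: 12 cis-4-(tert-butyldimethylsilyloxy)-5-[(E)-dodec-2-enamido]cyclohex-2-en-1-one (ring A: C3=O; C4=C5; O6–TBS; N on C1), via hydroxy enone 11 (not isolated)
Conditions: DBU (0.3 equiv), CH2Cl2, 0 °C; then TBSCl, imidazole, 0 °C to rt
Reagents that add atoms: tert-butyldimethylsilyl chloride, CC(C)(C)[Si](C)(C)Cl
Why: E1cB beta-elimination expels the acetal oxygen on C5 (a hemiketal alkoxide, a far better leaving group than an amidate), acetone is lost, and the freed O6–H is silylated in the same flask before a second elimination can occur.

Step 7
Reactants: 12 cis-4-(tert-butyldimethylsilyloxy)-5-[(E)-dodec-2-enamido]cyclohex-2-en-1-one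
Product: 13 trimethylsilyl enol ether C3(OTMS)=C4 carrying a C5 vinyl group on the C-face (trans to O6)
Conditions: CH2=CHMgBr (3 equiv), CuBr·SMe2 (0.2 equiv), TMSCl, THF, −78 °C; Et3N, aqueous NaHCO3
Reagents that add atoms: vinylmagnesium bromide, C=C[Mg]Br; chlorotrimethylsilane, C[Si](C)(C)Cl
Why: Copper-catalysed conjugate addition with silyl trapping. The vinyl group enters axially anti to the pseudoaxial gamma-silyloxy group, and the cis amide on the same face reinforces this, so C5 is set trans to O6; the enolate is fixed regiospecifically as the enol ether. The amide is deprotonated and does not act as an acceptor.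

Step 8
Reactants: 13 trimethylsilyl enol ether C3(OTMS)=C4 carrying a C5 vinyl group
Product: 14 C3 ketone with C4–OTMS on the O-face (trans to the C5 vinyl group)
Conditions: mCPBA, NaHCO3 (solid), CH2Cl2, −20 °C
Reagents that add atoms: 3-chloroperbenzoic acid, OOC(=O)c1cccc(Cl)c1
Why: Rubottom oxidation. The electron-rich enol ether is epoxidised far faster than the vinyl group or the conjugated amide, on the face opposite the pseudoaxial C5 vinyl group of the preferred half-chair (in the other half-chair the axial amide N–H can hydrogen-bond the peracid to the same face). Silyl migration then gives the alpha-silyloxy ketone with O4 trans to C7.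

Step 9
Reactants: 14 C3 ketone with C4–OTMS on the O-face
Product: 15 C3 ethynyl carbinol (C3–OH on the O-face; ethynyl on the C-face; C4–OTMS)
Conditions: HC≡CMgBr (5 equiv), CeCl3 (5 equiv), THF, −78 to −40 °C; aqueous NH4Cl
Reagents that add atoms: ethynylmagnesium bromide, C#C[Mg]Br
Why: Organocerium 1,2-addition, which suppresses enolisation toward the beta-amido carbon. In the chair with O4, C7 and O6 equatorial the metalated C1 amide is axial and blocks the axial trajectory, so the acetylide attacks equatorially from the C-face and sets the quaternary C3 with its oxygen on the O-face.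

Step 10
Reactants: 15 C3 ethynyl carbinol
Product: 16 O3/O4 isopropylidene acetal of the C3 ethynyl compound (C5 vinyl; O6–TBS)
Conditions: Me2C(OMe)2, PPTS (cat.), acetone, rt
Reagents that add atoms: 2,2-dimethoxypropane, COC(C)(C)OC
Why: Acid-catalysed transketalisation cleaves the labile secondary TMS ether in situ and closes the dioxolane on the cis-vicinal C3/C4 diol; the TBS ether and the tertiary propargylic centre tolerate PPTS.

Step 11
Reactants: 16 O3/O4 isopropylidene acetal of the C3 ethynyl compound
Product: 18 C5 hydroxymethyl compound (C7 alcohol), via aldehyde 17 (not isolated)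
Conditions: OsO4 (2 mol %), NaIO4, 2,6-lutidine, dioxane/H2O, rt; then NaBH4, MeOH, 0 °C
Reagents that add atoms: sodium periodate, [Na+].[O-]I(=O)(=O)=O
Why: Lemieux–Johnson cleavage takes the electron-rich monosubstituted alkene in preference to the electron-poor conjugated amide and the alkyne. The beta,beta'-dioxygenated aldehyde is reduced at once so that it cannot eliminate during the next two steps.

Step 12
Reactants: 18 C5 hydroxymethyl compound
Product: 19 C3 iodoethynyl compound
Conditions: NIS, AgNO3 (0.1 equiv), acetone, rt, dark
Reagents that add atoms: N-iodosuccinimide, O=C1CCC(=O)N1I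
Why: Silver-catalysed iodination of the terminal alkyne through the silver acetylide; alcohol, amide and acetal are inert under these near-neutral conditions.

Step 13
Reactants: 19 C3 iodoethynyl compound
Product: 21 (Z)-2-iodovinyl alcohol (C3 and iodine cis), via alkenylborane 20 (not isolated)
Conditions: Cy2BH (3.5 equiv, from BH3·SMe2 and cyclohexene), THF, 0 °C; then AcOH, 0 °C to rt; MeOH work-up
Reagents that add atoms: none
Why: Syn hydroboration of the 1-iodoalkyne places boron on the iodine-bearing carbon and hydrogen on C9, and protodeboronation with acetic acid proceeds with retention, so only the (Z)-iodoalkene can form. The hindered dialkylborane leaves the trans-disubstituted conjugated alkene of the side chain alone, and the O–B bond formed at the primary alcohol is cleaved on work-up.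

Step 14
Reactants: 21 (Z)-2-iodovinyl alcohol
Product: 22 ring A aldehyde with a (Z)-2-iodovinyl group on C3 (O3/O4 acetal; O6–TBS; N-dodecenoyl)
Conditions: Dess–Martin periodinane, NaHCO3, CH2Cl2, 0 °C to rt
Reagents that add atoms: none
Why: Buffered hypervalent-iodine oxidation of the only free hydroxyl. The aldehyde configuration at C5 (trans to both neighbours) is also the thermodynamic one, and the crude product is used directly to avoid beta-elimination on silica.

Step 15
Reactants: 22 ring A aldehyde with a (Z)-2-iodovinyl group on C3
Product: 23 bicyclic allylic alcohol (ring B closed; C7–OH exo; C8=C9)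
Conditions: CrCl2 (8 equiv), NiCl2 (0.1 equiv), DMSO/THF, 0.005 M, rt
Reagents that add atoms: none
Why: NiCl2 is reduced by divalent chromium to zerovalent nickel, which inserts into the C8–I bond with retention; the alkenyl group passes to trivalent chromium and the (Z)-alkenylchromium adds to the C7 aldehyde through a four-centre transition state, forming C7–C8. The closest known reaction type is the intramolecular Nozaki–Hiyama–Kishi cyclisation of formyl alkenyl iodides to cyclic allylic alcohols. Ring B closes in a 6-exo-trig mode with respect to the carbonyl, with the (Z)-alkene inside the ring, once ring A has flipped into the chair with C7 and C9 axial. The one new stereocentre, C7, should be controlled by the position of the chromium-bound oxygen: chromium and oxygen stay on the same side of the forming bond, and the endo side is filled by ring A (axial H on C1, the C2–C1–C6 bridge), so the alkoxide should form exo, syn to the C4 bridge and anti to C6, as the target requires. The step needs chemoselectivity for the aldehyde over the amide and the conjugated alkene, which alkenylchromium reagents provide, and neutral conditions so that the beta,beta'-dioxygenated aldehyde neither epimerises nor eliminates. Because C4 is an acetal oxygen there is no beta-keto aldehyde, and retention in both metal steps keeps the alkene geometry that the ring needs. High dilution suppresses intermolecular coupling while the ring flip is awaited.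

Step 16
Reactants: 23 bicyclic allylic alcohol
Product: 24 exo-8,9-epoxy C7 alcohol
Conditions: mCPBA, NaHCO3, CH2Cl2, 0 °C
Reagents that add atoms: 3-chloroperbenzoic acid, OOC(=O)c1cccc(Cl)c1
Why: Hydroxyl-directed (Henbest) epoxidation. The pseudoaxial exo C7–OH hydrogen-bonds the peracid and the exo face is also the convex one, so both effects put the epoxide cis to O7; the electron-poor side-chain alkene does not react.

Step 17
Reactants: 24 exo-8,9-epoxy C7 alcohol
Product: 25 C7 methyl ether
Conditions: MeI, Ag2O, 4 Å MS, MeCN, 40 °C, dark
Reagents that add atoms: iodomethane, CI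
Why: Purdie methylation under neutral conditions, which leaves the secondary amide N–H alone. The cis epoxy alcohol cannot undergo Payne rearrangement because O7 cannot reach the back side of the epoxide, and C7 keeps its configuration.

Step 18
Reactants: 25 C7 methyl ether
Product: 26 C3/C4 diol (O6–TBS retained)
Conditions: PPTS, MeOH, 45 °C
Reagents that add atoms: none
Why: Acid-catalysed transketalisation to methanol. The dioxolane spanning the bridgehead C3 and the bridge C4 is held at an unfavourable dihedral angle and should leave readily, while the hindered secondary TBS ether and the epoxide, whose back side is the concave face, should survive.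

Step 19
Reactants: 26 C3/C4 diol
Product: 27 C4 ketone O6-TBS ether
Conditions: IBX, DMSO, rt to 40 °C
Reagents that add atoms: none
Why: IBX oxidation of the only secondary hydroxyl; the tertiary C3–OH cannot be oxidised and IBX converts 1,2-diols to ketols without C–C cleavage. The product ketone has no enolisable alpha-hydrogen (C3 quaternary, C5 bridgehead).

Step 20
Reactants: 27 C4 ketone O6-TBS ether
Product: 28 target, (E)-N-dodec-2-enoyl bicyclic epoxy ketol
Conditions: HF·pyridine, pyridine, THF, 0 °C to rt
Reagents that add atoms: none
Why: Buffered fluoride desilylation frees O6 under mildly acidic conditions, which avoids retro-aldol cleavage of the beta-hydroxy ketone; beta-elimination is impossible at the bridgehead.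

## Compound list

1 | (−)-quinic acid | O[C@@H]1C[C@](O)(C(=O)O)C[C@@H](O)[C@H]1O | starting material
2 | quinic acid 1,5-lactone 3,4-O-isopropylidene acetal | O=C1O[C@@H]2C[C@@]1(O)C[C@H]3OC(C)(C)O[C@@H]23 | intermediate
3 | methyl 3,4-O-isopropylidenequinate | O[C@@H]1C[C@](O)(C(=O)OC)C[C@H]2OC(C)(C)O[C@@H]12 | intermediate
4 | 5-O-triflate of 3 | O=S(=O)(O[C@@H]1C[C@](O)(C(=O)OC)C[C@H]2OC(C)(C)O[C@@H]12)C(F)(F)F | intermediate (not isolated)
5 | methyl 5-azido-5-deoxy-3,4-O-isopropylidene-5-epi-quinate | [N-]=[N+]=N[C@H]1C[C@](O)(C(=O)OC)C[C@H]2OC(C)(C)O[C@@H]12 | intermediate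
6 | (E)-dodec-2-enoic acid | CCCCCCCCC/C=C/C(=O)O | starting material
7 | methyl 5-amino-5-deoxy-3,4-O-isopropylidene-5-epi-quinate | N[C@H]1C[C@](O)(C(=O)OC)C[C@H]2OC(C)(C)O[C@@H]12 | intermediate (not isolated)
8 | methyl 5-deoxy-5-[(E)-dodec-2-enamido]-3,4-O-isopropylidene-5-epi-quinate | CCCCCCCCC/C=C/C(=O)N[C@H]1C[C@](O)(C(=O)OC)C[C@H]2OC(C)(C)O[C@@H]12 | intermediate
9 | 1-(hydroxymethyl) diol from reduction of 8 | CCCCCCCCC/C=C/C(=O)N[C@H]1C[C@](O)(CO)C[C@H]2OC(C)(C)O[C@@H]12 | intermediate (not isolated)
10 | all-cis 5-[(E)-dodec-2-enamido]-3,4-(isopropylidenedioxy)cyclohexan-1-one | CCCCCCCCC/C=C/C(=O)N[C@H]1CC(=O)C[C@H]2OC(C)(C)O[C@@H]12 | intermediate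
11 | cis-5-[(E)-dodec-2-enamido]-4-hydroxycyclohex-2-en-1-one | CCCCCCCCC/C=C/C(=O)N[C@H]1CC(=O)C=C[C@H]1O | intermediate (not isolated)
12 | cis-4-(tert-butyldimethylsilyloxy)-5-[(E)-dodec-2-enamido]cyclohex-2-en-1-one | CCCCCCCCC/C=C/C(=O)N[C@H]1CC(=O)C=C[C@H]1O[Si](C)(C)C(C)(C)C | intermediate
13 | trimethylsilyl enol ether C3(OTMS)=C4 with C5 vinyl trans to O6 | CCCCCCCCC/C=C/C(=O)N[C@H]1CC(O[Si](C)(C)C)=C[C@H](C=C)[C@H]1O[Si](C)(C)C(C)(C)C | intermediate
14 | C3 ketone with C4–OTMS on the O-face | CCCCCCCCC/C=C/C(=O)N[C@H]1CC(=O)[C@@H](O[Si](C)(C)C)[C@H](C=C)[C@H]1O[Si](C)(C)C(C)(C)C | intermediate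
15 | C3 ethynyl carbinol (C4–OTMS) | CCCCCCCCC/C=C/C(=O)N[C@H]1C[C@](O)(C#C)[C@@H](O[Si](C)(C)C)[C@H](C=C)[C@H]1O[Si](C)(C)C(C)(C)C | intermediate
16 | O3/O4 isopropylidene acetal with C3 ethynyl and C5 vinyl | CCCCCCCCC/C=C/C(=O)N[C@H]1C[C@@]2(C#C)OC(C)(C)O[C@H]2[C@H](C=C)[C@H]1O[Si](C)(C)C(C)(C)C | intermediate
17 | C5 carbaldehyde with C3 ethynyl | CCCCCCCCC/C=C/C(=O)N[C@H]1C[C@@]2(C#C)OC(C)(C)O[C@H]2[C@H](C=O)[C@H]1O[Si](C)(C)C(C)(C)C | intermediate (not isolated)
18 | C5 hydroxymethyl compound with C3 ethynyl | CCCCCCCCC/C=C/C(=O)N[C@H]1C[C@@]2(C#C)OC(C)(C)O[C@H]2[C@H](CO)[C@H]1O[Si](C)(C)C(C)(C)C | intermediate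
19 | C3 iodoethynyl compound | CCCCCCCCC/C=C/C(=O)N[C@H]1C[C@@]2(C#CI)OC(C)(C)O[C@H]2[C@H](CO)[C@H]1O[Si](C)(C)C(C)(C)C | intermediate
20 | (Z)-1-iodo-1-(dicyclohexylboryl)alkene with O7 dicyclohexylborinate | CCCCCCCCC/C=C/C(=O)N[C@H]1C[C@@]2(/C=C(\I)B(C3CCCCC3)C3CCCCC3)OC(C)(C)O[C@H]2[C@H](COB(C3CCCCC3)C3CCCCC3)[C@H]1O[Si](C)(C)C(C)(C)C | intermediate (not isolated)
21 | (Z)-2-iodovinyl alcohol | CCCCCCCCC/C=C/C(=O)N[C@H]1C[C@@]2(/C=C\I)OC(C)(C)O[C@H]2[C@H](CO)[C@H]1O[Si](C)(C)C(C)(C)C | intermediate
22 | ring A aldehyde with (Z)-2-iodovinyl group on C3 | CCCCCCCCC/C=C/C(=O)N[C@H]1C[C@@]2(/C=C\I)OC(C)(C)O[C@H]2[C@H](C=O)[C@H]1O[Si](C)(C)C(C)(C)C | intermediate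
23 | bicyclic allylic alcohol (C7–OH exo) | CCCCCCCCC/C=C/C(=O)N[C@H]1C[C@@]23OC(C)(C)O[C@H]2[C@@H]([C@H]1O[Si](C)(C)C(C)(C)C)[C@H](O)C=C3 | intermediate
24 | exo-8,9-epoxy C7 alcohol | CCCCCCCCC/C=C/C(=O)N[C@H]1C[C@@]23OC(C)(C)O[C@H]2[C@@H]([C@H]1O[Si](C)(C)C(C)(C)C)[C@H](O)[C@@H]4O[C@@H]43 | intermediate
25 | C7 methyl ether | CCCCCCCCC/C=C/C(=O)N[C@H]1C[C@@]23OC(C)(C)O[C@H]2[C@@H]([C@H]1O[Si](C)(C)C(C)(C)C)[C@H](OC)[C@@H]4O[C@@H]43 | intermediate
26 | C3/C4 diol | CCCCCCCCC/C=C/C(=O)N[C@H]1C[C@@]2(O)[C@@H](O)[C@@H]([C@H]1O[Si](C)(C)C(C)(C)C)[C@H](OC)[C@@H]3O[C@@H]32 | intermediate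
27 | C4 ketone O6-TBS ether | CCCCCCCCC/C=C/C(=O)N[C@H]1C[C@@]2(O)C(=O)[C@@H]([C@H]1O[Si](C)(C)C(C)(C)C)[C@H](OC)[C@@H]3O[C@@H]32 | intermediate
28 | target (CNP0137540.1) | CCCCCCCCC/C=C/C(=O)N[C@H]1C[C@@]2(O)C(=O)[C@@H]([C@H]1O)[C@H](OC)[C@@H]1O[C@@H]12 | target

## Step count and least certain steps

Total step count: 20. Longest linear sequence: 20 steps (1 to 28; 6 enters at step 4).

Step 15 (key step). The most likely failures are poor facial selectivity at C7, if the chromium alkoxide forms on the endo side, and slow closure, because ring A has no conformational lock and must flip into the diaxial chair, which gives protodemetalation time to compete. The fallback corrects C7 by substitution and does not rely on the ring closure for it. It sets out from 22. If closure gives mainly the C7 epimer F1, a Mitsunobu reaction (4-nitrobenzoic acid, PPh3, DIAD, toluene) would give the inverted 4-nitrobenzoate F2; the carboxylate enters from the open exo face and SN2' attack at C9 is blocked by the quaternary C3. Methanolysis (K2CO3, MeOH) returns to the route at 23.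

Step 3. Substitution at a ring carbon flanked by a cis oxygen may be slow and E2 elimination toward C2 may take over. The fallback replaces the displacement by a reduction. It sets out from 3: Dess–Martin oxidation of the secondary hydroxyl would give the ketone F3, hydroxylamine (NH2OH·HCl, NaOAc, MeOH) the oxime F4, and hydrogenation (H2, PtO2, AcOH) should add hydrogen from the face opposite the acetal and the axial tertiary hydroxyl. This gives amine 7, where the route is rejoined at the coupling stage of step 4.

Step 6. The base may expel the amide in place of, or after, the acetal oxygen, and a second elimination would aromatise the ring. The fallback uses acid, under which an amide nitrogen cannot leave. It sets out from 10: aqueous CF3CO2H would hydrolyse the acetal to the dihydroxy ketone F5, and warming in AcOH should dehydrate the beta-hydroxy ketone to 11. The route is rejoined at 11, which is silylated as in step 6 to 12.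

Step 8. The peracid may approach from the C-face if the half-chair with the axial amide reacts unassisted, and some epoxidation of the vinyl group is possible. The fallback oxidises the enolate itself with a bulky oxygen donor that cannot touch the alkene. It sets out from 13: MeLi regenerates the lithium enolate, and 2-(phenylsulfonyl)-3-phenyloxaziridine at −78 °C should hydroxylate C4 anti to the vinyl group to give the hydroxy ketone F6. Silylation (TMSCl, imidazole) returns to the route at 14.

Step 13. Hydroboration next to a quaternary acetal carbon may be incomplete, and the hydroxyl and amide consume borane. The fallback is a concerted hydrogen transfer: diimide generated from 2-nitrobenzenesulfonylhydrazide and Et3N would reduce 19 directly to 21 with the same syn outcome. It sets out from 19 and returns at 21 and adds no compound of its own (F0). Its own risk is partial saturation of the side-chain alkene, to be limited by stoichiometry.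

## Further compounds

F1 | step 15 | C7 epimer of 23 (C7–OH endo) | CCCCCCCCC/C=C/C(=O)N[C@H]1C[C@@]23OC(C)(C)O[C@H]2[C@@H]([C@H]1O[Si](C)(C)C(C)(C)C)[C@@H](O)C=C3
F2 | step 15 | 4-nitrobenzoate of 23 (C7 ester exo) | CCCCCCCCC/C=C/C(=O)N[C@H]1C[C@@]23OC(C)(C)O[C@H]2[C@@H]([C@H]1O[Si](C)(C)C(C)(C)C)[C@H](OC(=O)c4ccc(cc4)[N+](=O)[O-])C=C3
F3 | step 3 | methyl 5-dehydro-3,4-O-isopropylidenequinate (C1 ketone of ring A) | O=C1C[C@](O)(C(=O)OC)C[C@H]2OC(C)(C)O[C@@H]12
F4 | step 3 | oxime of F3 | ON=C1C[C@](O)(C(=O)OC)C[C@H]2OC(C)(C)O[C@@H]12
F5 | step 6 | all-cis 5-[(E)-dodec-2-enamido]-3,4-dihydroxycyclohexan-1-one | CCCCCCCCC/C=C/C(=O)N[C@H]1CC(=O)C[C@@H](O)[C@H]1O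
F6 | step 8 | C4-hydroxy ketone (free alcohol corresponding to 14) | CCCCCCCCC/C=C/C(=O)N[C@H]1CC(=O)[C@@H](O)[C@H](C=C)[C@H]1O[Si](C)(C)C(C)(C)C
F0 | step 13 | none | none
A1 | alternative 1 | O6 carbamate of the nitrogen-free bicycle | NC(=O)O[C@H]1CC[C@@]2(O)C(=O)[C@@H]1[C@H](OC)[C@@H]3O[C@@H]32
A2 | alternative 1 | cis-fused oxazolidinone across C1 and C6 | O=C1N[C@H]2C[C@@]3(O)C(=O)[C@@H]([C@H]2O1)[C@H](OC)[C@@H]4O[C@@H]43
A3 | alternative 2 | cis-cyclooctenone with C5-bound aldehyde (N-Boc, O6 silyl ether) | CC(C)(C)OC(=O)N[C@H]1CC(=O)/C=C\[C@@H](OC)[C@@H](C=O)[C@H]1O[Si](C)(C)C(C)(C)C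
A4 | alternative 2 | bridged tertiary acyloin (N-Boc, O6 silyl ether) | CC(C)(C)OC(=O)N[C@H]1C[C@@]2(O)C(=O)[C@@H]([C@H]1O[Si](C)(C)C(C)(C)C)[C@H](OC)C=C2
A5 | alternative 3 | cyclooctadiene with C3-bound aldoxime (N-Boc, O3 trimethylsilyl ether) | CC(C)(C)OC(=O)N[C@H]1C[C@@](O[Si](C)(C)C)(C=NO)/C=C\[C@@H](OC)/C=C\1
A6 | alternative 3 | isoxazoline-bridged bicyclo[3.3.1]nonene | CC(C)(C)OC(=O)N[C@H]1C[C@@]2(O[Si](C)(C)C)C3=NO[C@@H]1[C@H]3[C@H](OC)C=C2
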